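**Retrosynthetic overview** (germacrane numbering: C1 ketone, C2=C3, C4(Me)=C5, C6 ester carbinol, C7, C8 lactone carbinol, C9H2, C10 with Me and ring O, C11(=C13)–C12)
1. Enabling feature: C10 is C2 of the 3(2H)-furanone ring (O, C10, C1, C2, C3), flanked by the ring oxygen and the C1 ketone, so its enolate is a planar aromatic furan-3-olate; C9 is the CH2 next to the C8 carbinol, i.e. the terminal carbon of a C8–C9 epoxide.
2. Target ⇐ γ-lactone (C8–O–C12, formed last) by allylic oxidation of a C7 isopropenyl group and oxidative lactonisation onto the C8 hydroxyl.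
3. ⇐ one-pot furanone formation (O–C3) and dearomative, stereoconvergent C9–C10 closure (nine-membered oxacycle = ten-membered carbocycle) from an acyclic α'-hydroxy ynone epoxide.
4. ⇐ Sonogashira union (C3–C4) of a Z-vinyl iodide with stereorandom pent-1-yne-3,4-diol; C6 ester from a Sharpless-derived (2S,3R)-epoxy acid.
5. ⇐ all-syn C6/C7/C8 triad by Evans deconjugative syn-aldol (C6–C7), chloromethyl ketone homologation (C8–C9) and 1,3-syn reduction. Ring order: epoxide (temporary) → furanone → macrocycle → lactone.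

Key step: step 15

**Route**

Step 1
Reactants: 1 but-2-yn-1-ol
Product: 3 (Z)-3-iodobut-2-en-1-ol, via sodium alkenylalanate 2 (not isolated)
Conditions: NaAlH2(OCH2CH2OMe)2, THF, 0 → 23 °C; then I2, −78 → 0 °C
Reagents that add atoms: iodine ([I][I])
Why: Hydroxyl-directed trans-hydroalumination places aluminium on the distal alkyne carbon cis to the carbinol carbon, and iodinolysis with retention should give the Z-vinyl iodide (hydroalumination–iodination).

Step 2
Reactants: 3 (Z)-3-iodobut-2-en-1-ol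
Product: 4 (Z)-3-iodobut-2-enal
Conditions: MnO2, CH2Cl2, 23 °C, dark; used at once
Reagents that add atoms: none
Why: Allylic alcohol oxidation with MnO2 leaves the vinyl iodide untouched, and immediate use should preserve the Z geometry.

Step 3
Reactants: 5 (S)-4-benzyl-1,3-oxazolidin-2-one; 6 3-methylbut-2-enoyl chloride
Product: 8 (S)-4-benzyl-3-(3-methylbut-2-enoyl)-1,3-oxazolidin-2-one, via lithiated oxazolidinone 7 (not isolated)
Conditions: n-BuLi, THF, −78 °C; then 6, −78 → 0 °C
Reagents that add atoms: none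
Why: N-Acylation of the lithiated Evans auxiliary by the acid chloride (imide formation).

Step 4
Reactants: 8 (S)-4-benzyl-3-(3-methylbut-2-enoyl)-1,3-oxazolidin-2-one; 4 (Z)-3-iodobut-2-enal
Product: 10 (4S)-4-benzyl-3-[(2S,3S,4Z)-3-hydroxy-5-iodo-2-(prop-1-en-2-yl)hex-4-enoyl]-1,3-oxazolidin-2-one, via boron dienolate 9 (not isolated)
Conditions: n-Bu2BOTf, Et3N, CH2Cl2, −78 → 0 °C; then 4, −78 → 0 °C; H2O2, MeOH, pH 7 buffer
Reagents that add atoms: none
Why: Evans boron aldol in its deconjugative form (γ-enolisation, α-attack): the Z-dienolate reacts through a chair Zimmerman–Traxler transition state on the face away from the benzyl group, which should set C7 (isopropenyl) and C6 (hydroxyl) syn in the absolute sense dictated by the (S)-auxiliary.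

Step 5
Reactants: 10 (4S)-4-benzyl-3-[(2S,3S,4Z)-3-hydroxy-5-iodo-2-(prop-1-en-2-yl)hex-4-enoyl]-1,3-oxazolidin-2-one
Product: 11 (2S,3S,4Z)-3-hydroxy-5-iodo-N-methoxy-N-methyl-2-(prop-1-en-2-yl)hex-4-enamide
Conditions: MeNH(OMe)·HCl, AlMe3, CH2Cl2, −20 → 0 °C
Reagents that add atoms: N,O-dimethylhydroxylamine hydrochloride (CNOC.Cl)
Why: Aluminium amide transamination of the β-hydroxy imide (Weinreb amide formation) removes the auxiliary and should not epimerise C7.

Step 6
Reactants: 11 (2S,3S,4Z)-3-hydroxy-5-iodo-N-methoxy-N-methyl-2-(prop-1-en-2-yl)hex-4-enamide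
Product: 12 (3S,4S,5Z)-1-chloro-4-hydroxy-6-iodo-3-(prop-1-en-2-yl)hept-5-en-2-one
Conditions: ICH2Cl, MeLi·LiBr, THF/Et2O, −78 °C; then aq. NH4Cl; used without delay
Reagents that add atoms: chloroiodomethane (ClCI)
Why: Homologation of the Weinreb amide with chloromethyllithium generated in the presence of the substrate (carbenoid acylation, single addition) installs C9 as CH2Cl, the iodine–lithium exchange being far faster at ICH2Cl than at the vinyl iodide.

Step 7
Reactants: 12 (3S,4S,5Z)-1-chloro-4-hydroxy-6-iodo-3-(prop-1-en-2-yl)hept-5-en-2-one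
Product: 13 (2R,3S,4S,5Z)-1-chloro-6-iodo-3-(prop-1-en-2-yl)hept-5-ene-2,4-diol
Conditions: Et2BOMe, NaBH4, THF/MeOH 4:1, −78 °C; then AcOH, MeOH co-evaporation
Reagents that add atoms: none
Why: Narasaka–Prasad reduction: boron chelation of the β-hydroxy ketone directs external hydride so that C8 is set 1,3-syn to C6, which should complete the all-syn C6/C7/C8 triad.

Step 8
Reactants: 13 (2R,3S,4S,5Z)-1-chloro-6-iodo-3-(prop-1-en-2-yl)hept-5-ene-2,4-diol
Product: 14 (3S,4S,5Z)-6-iodo-2-methyl-3-[(2R)-oxiran-2-yl]hepta-1,5-dien-4-ol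
Conditions: K2CO3, MeOH, 0 °C
Reagents that add atoms: none
Why: Intramolecular Williamson closure of the chlorohydrin (3-exo-tet) gives the terminal C8–C9 epoxide with C8 unchanged and leaves the C6 hydroxyl free.

Step 9
Reactants: 15 (E)-2-methylbut-2-en-1-ol
Product: 16 [(2R,3R)-2,3-dimethyloxiran-2-yl]methanol
Conditions: Ti(OiPr)4 (cat.), D-(−)-diisopropyl tartrate (cat.), t-BuOOH, 4 Å MS, CH2Cl2, −20 °C
Reagents that add atoms: tert-butyl hydroperoxide (CC(C)(C)OO)
Why: Sharpless asymmetric epoxidation, in which the D-(−)-tartrate should deliver oxygen to the alkene face that gives the (2R,3R)-epoxy alcohol.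

Step 10
Reactants: 16 [(2R,3R)-2,3-dimethyloxiran-2-yl]methanol
Product: 18 (2S,3R)-2,3-dimethyloxirane-2-carboxylic acid, via epoxy aldehyde 17 (not isolated)
Conditions: TEMPO (cat.), PhI(OAc)2, MeCN/H2O 1:1, 23 °C
Reagents that add atoms: water (O)
Why: Oxoammonium (TEMPO) oxidation in wet acetonitrile takes the primary alcohol through the aldehyde to the acid without opening the epoxide.

Step 11
Reactants: 14 (3S,4S,5Z)-6-iodo-2-methyl-3-[(2R)-oxiran-2-yl]hepta-1,5-dien-4-ol; 18 (2S,3R)-2,3-dimethyloxirane-2-carboxylic acid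
Product: 20 (3S,4S,5Z)-6-iodo-2-methyl-3-[(2R)-oxiran-2-yl]hepta-1,5-dien-4-yl (2S,3R)-2,3-dimethyloxirane-2-carboxylate, via mixed anhydride 19 (not isolated)
Conditions: 2,4,6-Cl3C6H2COCl, Et3N, toluene, 23 °C; then 14, DMAP, 23 °C
Reagents that add atoms: none
Why: Yamaguchi esterification acylates the hindered allylic C6 hydroxyl with retention, and the acid has no epimerisable α-hydrogen.

Step 12
Reactants: 21 pent-3-en-1-yne (E/Z mixture)
Product: 22 pent-1-yne-3,4-diol (mixture of stereoisomers)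
Conditions: K2OsO4·2H2O (cat.), NMO, acetone/H2O, 0 → 23 °C
Reagents that add atoms: 4-methylmorpholine N-oxide (C[N+]1([O-])CCOCC1); water (O)
Why: Upjohn syn-dihydroxylation of the enyne alkene with the alkyne inert; the stereoisomer mixture is immaterial because one carbinol becomes the C1 ketone and the other (C10) is enolised in step 15.

Step 13
Reactants: 20 (3S,4S,5Z)-6-iodo-2-methyl-3-[(2R)-oxiran-2-yl]hepta-1,5-dien-4-yl (2S,3R)-2,3-dimethyloxirane-2-carboxylate; 22 pent-1-yne-3,4-diol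
Product: 23 (3S,4R,5Z)-9,10-dihydroxy-2,6-dimethyl-3-[(2R)-oxiran-2-yl]undeca-1,5-dien-7-yn-4-yl (2S,3R)-2,3-dimethyloxirane-2-carboxylate (mixture at the two carbinols)
Conditions: PdCl2(PPh3)2 (cat.), CuI (cat.), i-Pr2NH, THF, 23 °C
Reagents that add atoms: none
Why: Sonogashira coupling of the vinyl iodide with the terminal alkyne proceeds with retention of the Z geometry and tolerates free hydroxyls, epoxides and the ester.

Step 14
Reactants: 23 (3S,4R,5Z)-9,10-dihydroxy-2,6-dimethyl-3-[(2R)-oxiran-2-yl]undeca-1,5-dien-7-yn-4-yl (2S,3R)-2,3-dimethyloxirane-2-carboxylate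
Product: 24 (3S,4R,5Z)-10-hydroxy-2,6-dimethyl-3-[(2R)-oxiran-2-yl]-9-oxoundeca-1,5-dien-7-yn-4-yl (2S,3R)-2,3-dimethyloxirane-2-carboxylate (both carbinol epimers)
Conditions: MnO2, CH2Cl2, 23 °C
Reagents that add atoms: none
Why: Selective propargylic oxidation: MnO2 should oxidise only the enyne-activated carbinol (C1) and leave the unactivated secondary hydroxyl at C10.

Step 15
Reactants: 24 (3S,4R,5Z)-10-hydroxy-2,6-dimethyl-3-[(2R)-oxiran-2-yl]-9-oxoundeca-1,5-dien-7-yn-4-yl (2S,3R)-2,3-dimethyloxirane-2-carboxylate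
Product: 26 (4Z,6R,7R,8S,10R)-8-hydroxy-1-oxo-3,10-epoxygermacra-2,4,11(13)-trien-6-yl (2S,3R)-2,3-dimethyloxirane-2-carboxylate, via furanone 25 (not isolated)
Conditions: Cs2CO3, MeCN/t-BuOH 9:1, 0.002 M (slow addition of 24), 60 °C
Reagents that add atoms: none
Why: Proposed new method: Cs2CO3 first triggers the known 5-endo-dig oxa-Michael cyclisation of the α'-hydroxy ynone to furanone 25, whose C10–H, flanked by the ring oxygen and the C1 ketone, is then removed to give a planar aromatic furan-3-olate that attacks the terminal epoxide carbon C9 in an SN2 opening with dearomatisation, so that the C9–C10 bond, the quaternary C10 and the free C8 hydroxyl arise in one base-catalysed isomerisation. The closest known reaction types are the C2-alkylation of 2-methyl-3(2H)-furanone enolates by primary halides and the opening of epoxides by ketone enolates to γ-hydroxy ketones; their union in a medium-ring closure is new. Ring closures: the furanone by O-attack on C3 (5-endo-dig), then the nine-membered oxacycle, which is the ten-membered carbocycle counted through C1 and C2, by endo-mode opening of the epoxide at its distal carbon with C8 keeping its configuration. C10 is set under substrate control: enolisation erases the C10 mixture (stereoconvergence), and the tether, held by the Z-C4=C5 bond and the C6, C7 and C8 stereocentres, is expected to reach C10 over the furan face that keeps the C6 acyloxy and C7 isopropenyl groups outside the forming ring with the C8–O bond anti to the incoming carbon, which corresponds to 10R. The step needs C- over O-alkylation (O-attack would force the tether into the furan plane as a strained 3,5-bridged furan, and t-BuOH hydrogen-bonds the oxygen), attack at C9 and not C8 (terminal, unhindered carbon), cyclisation over oligomerisation (high dilution) and no acyl migration or epimerisation (weak base that never accumulates the C8 alkoxide).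

Step 16
Reactants: 26 (4Z,6R,7R,8S,10R)-8-hydroxy-1-oxo-3,10-epoxygermacra-2,4,11(13)-trien-6-yl (2S,3R)-2,3-dimethyloxirane-2-carboxylate
Product: 27 (4Z,6R,7R,8S,10R)-8,12-dihydroxy-1-oxo-3,10-epoxygermacra-2,4,11(13)-trien-6-yl (2S,3R)-2,3-dimethyloxirane-2-carboxylate
Conditions: SeO2 (cat.), t-BuOOH, CH2Cl2, 0 → 23 °C
Reagents that add atoms: tert-butyl hydroperoxide (CC(C)(C)OO)
Why: Riley-type allylic oxidation (ene reaction, then [2,3]-sigmatropic shift) should hydroxylate the methyl group of the 1,1-disubstituted alkene, the conjugated, electron-poor C4=C5 bond and its methyl group being deactivated.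

Step 17
Reactants: 27 (4Z,6R,7R,8S,10R)-8,12-dihydroxy-1-oxo-3,10-epoxygermacra-2,4,11(13)-trien-6-yl (2S,3R)-2,3-dimethyloxirane-2-carboxylate
Product: 30 CNP0258430.2, (4Z,6R,7R,8S,10R)-6-{[(2S,3R)-2,3-dimethyloxiran-2-yl]carbonyloxy}-1-oxo-3,10-epoxygermacra-2,4,11(13)-trien-12,8-olide, via hydroxy enal 28 (not isolated), via lactol 29 (not isolated)
Conditions: TEMPO (cat.), PhI(OAc)2, CH2Cl2, 23 °C
Reagents that add atoms: none
Why: Oxidative lactonisation: the primary allylic alcohol is oxidised to the enal, the C8 hydroxyl closes the lactol (5-exo-trig) and a second oxidation should give the α-methylene-γ-butyrolactone, trans-fused because C7 and C8 are already set.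

**Compound list**

1 | but-2-yn-1-ol | CC#CCO | starting material
2 | sodium alkenylalanate (five-membered oxaaluminacycle from 1, two 2-methoxyethoxy groups on aluminium; not isolated) | CC1=CCO[Al-]1(OCCOC)OCCOC.[Na+] | intermediate
3 | (Z)-3-iodobut-2-en-1-ol | C/C(I)=C/CO | intermediate
4 | (Z)-3-iodobut-2-enal | C/C(I)=C/C=O | intermediate
5 | (S)-4-benzyl-1,3-oxazolidin-2-one | O=C1N[C@@H](Cc2ccccc2)CO1 | starting material
6 | 3-methylbut-2-enoyl chloride | CC(C)=CC(=O)Cl | starting material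
7 | N-lithio derivative of 5 (not isolated) | [Li]N1[C@@H](Cc2ccccc2)COC1=O | intermediate
8 | (S)-4-benzyl-3-(3-methylbut-2-enoyl)-1,3-oxazolidin-2-one | CC(C)=CC(=O)N1[C@@H](Cc2ccccc2)COC1=O | intermediate
9 | di-n-butylboron Z-dienolate of 8 (not isolated) | C=C(C)/C=C(\OB(CCCC)CCCC)N1[C@@H](Cc2ccccc2)COC1=O | intermediate
10 | (4S)-4-benzyl-3-[(2S,3S,4Z)-3-hydroxy-5-iodo-2-(prop-1-en-2-yl)hex-4-enoyl]-1,3-oxazolidin-2-one | O=C(N1[C@@H](Cc2ccccc2)COC1=O)[C@@H](C(C)=C)[C@H](O)/C=C(/C)I | intermediate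
11 | (2S,3S,4Z)-3-hydroxy-5-iodo-N-methoxy-N-methyl-2-(prop-1-en-2-yl)hex-4-enamide | CON(C)C(=O)[C@@H](C(C)=C)[C@H](O)/C=C(/C)I | intermediate
12 | (3S,4S,5Z)-1-chloro-4-hydroxy-6-iodo-3-(prop-1-en-2-yl)hept-5-en-2-one | ClCC(=O)[C@@H](C(C)=C)[C@H](O)/C=C(/C)I | intermediate
13 | (2R,3S,4S,5Z)-1-chloro-6-iodo-3-(prop-1-en-2-yl)hept-5-ene-2,4-diol | ClC[C@H](O)[C@@H](C(C)=C)[C@H](O)/C=C(/C)I | intermediate
14 | (3S,4S,5Z)-6-iodo-2-methyl-3-[(2R)-oxiran-2-yl]hepta-1,5-dien-4-ol | C1O[C@@H]1[C@@H](C(C)=C)[C@H](O)/C=C(/C)I | intermediate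
15 | (E)-2-methylbut-2-en-1-ol | C/C=C(\C)CO | starting material
16 | [(2R,3R)-2,3-dimethyloxiran-2-yl]methanol | OC[C@@]1(C)O[C@@H]1C | intermediate
17 | (2S,3R)-2,3-dimethyloxirane-2-carbaldehyde (not isolated) | O=C[C@@]1(C)O[C@@H]1C | intermediate
18 | (2S,3R)-2,3-dimethyloxirane-2-carboxylic acid | OC(=O)[C@@]1(C)O[C@@H]1C | intermediate
19 | mixed anhydride of 18 with 2,4,6-trichlorobenzoic acid (not isolated) | O=C(OC(=O)c1c(Cl)cc(Cl)cc1Cl)[C@@]2(C)O[C@@H]2C | intermediate
20 | (3S,4S,5Z)-6-iodo-2-methyl-3-[(2R)-oxiran-2-yl]hepta-1,5-dien-4-yl (2S,3R)-2,3-dimethyloxirane-2-carboxylate | C1O[C@@H]1[C@@H](C(C)=C)[C@H](OC(=O)[C@@]2(C)O[C@@H]2C)/C=C(/C)I | intermediate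
21 | pent-3-en-1-yne (E/Z mixture) | C#CC=CC | starting material
22 | pent-1-yne-3,4-diol (mixture of stereoisomers) | C#CC(O)C(C)O | intermediate
23 | (3S,4R,5Z)-9,10-dihydroxy-2,6-dimethyl-3-[(2R)-oxiran-2-yl]undeca-1,5-dien-7-yn-4-yl (2S,3R)-2,3-dimethyloxirane-2-carboxylate (mixture at the two carbinols) | C1O[C@@H]1[C@@H](C(C)=C)[C@H](OC(=O)[C@@]2(C)O[C@@H]2C)/C=C(/C)C#CC(O)C(C)O | intermediate
24 | (3S,4R,5Z)-10-hydroxy-2,6-dimethyl-3-[(2R)-oxiran-2-yl]-9-oxoundeca-1,5-dien-7-yn-4-yl (2S,3R)-2,3-dimethyloxirane-2-carboxylate (both carbinol epimers) | C1O[C@@H]1[C@@H](C(C)=C)[C@H](OC(=O)[C@@]2(C)O[C@@H]2C)/C=C(/C)C#CC(=O)C(C)O | intermediate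
25 | (3S,4R,5Z)-2-methyl-6-(5-methyl-4-oxo-4,5-dihydrofuran-2-yl)-3-[(2R)-oxiran-2-yl]hepta-1,5-dien-4-yl (2S,3R)-2,3-dimethyloxirane-2-carboxylate (both furanone epimers; not isolated) | C1O[C@@H]1[C@@H](C(C)=C)[C@H](OC(=O)[C@@]2(C)O[C@@H]2C)/C=C(/C)C3=CC(=O)C(C)O3 | intermediate
26 | (4Z,6R,7R,8S,10R)-8-hydroxy-1-oxo-3,10-epoxygermacra-2,4,11(13)-trien-6-yl (2S,3R)-2,3-dimethyloxirane-2-carboxylate (11-oxabicyclo[6.2.1]undecadienone with C8–OH and C7 isopropenyl) | O[C@H]1C[C@@]2(C)OC(=CC2=O)/C(C)=C\[C@@H](OC(=O)[C@@]3(C)O[C@@H]3C)[C@@H]1C(C)=C | intermediate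
27 | (4Z,6R,7R,8S,10R)-8,12-dihydroxy-1-oxo-3,10-epoxygermacra-2,4,11(13)-trien-6-yl (2S,3R)-2,3-dimethyloxirane-2-carboxylate | O[C@H]1C[C@@]2(C)OC(=CC2=O)/C(C)=C\[C@@H](OC(=O)[C@@]3(C)O[C@@H]3C)[C@@H]1C(CO)=C | intermediate
28 | 12-aldehyde of 27 (8-hydroxy enal; not isolated) | O[C@H]1C[C@@]2(C)OC(=CC2=O)/C(C)=C\[C@@H](OC(=O)[C@@]3(C)O[C@@H]3C)[C@@H]1C(C=O)=C | intermediate
29 | 12,8-lactol of 28 (epimers at C12; not isolated) | C=C1C(O)O[C@H]2C[C@@]3(C)OC(=CC3=O)/C(C)=C\[C@@H](OC(=O)[C@@]4(C)O[C@@H]4C)[C@H]12 | intermediate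
30 | CNP0258430.2, (4Z,6R,7R,8S,10R)-6-{[(2S,3R)-2,3-dimethyloxiran-2-yl]carbonyloxy}-1-oxo-3,10-epoxygermacra-2,4,11(13)-trien-12,8-olide | C=C1C(=O)O[C@H]2C[C@@]3(C)OC(=CC3=O)/C(C)=C\[C@@H](OC(=O)[C@@]3(C)O[C@@H]3C)[C@H]12 | target

**Step count**

Total: 17 steps. Longest linear sequence: 13 steps (steps 1, 2, 4, 5, 6, 7, 8, 11, 13, 14, 15, 16, 17).

**Steps most likely to fail**

1. Step 15 (Proposed new method). What may go wrong: alkylation at the enolate oxygen or oligomerisation outruns the slow attack of the furan-3-olate carbon on the unactivated epoxide, or the ring closes over the wrong furan face. The fallback uses known chemistry, sets out from 24 and comes back at 26. Brief treatment of 24 with catalytic Cs2CO3 in MeCN at 0 °C gives furanone 25, which is isolated. LiI/AcOH in THF opens the terminal epoxide at C9 to the C9-iodo C8-hydroxy furanone F1, and Et3SiCl/imidazole gives its C8 triethylsilyl ether F2. KN(SiMe3)2 in THF/DMPU at −78 → 0 °C under high dilution then closes the C9–C10 bond by the known C2-alkylation of a 2-methyl-3(2H)-furanone enolate with a primary iodide, giving the C8-O-triethylsilyl ether of the macrocycle F3; the low temperature and tight potassium enolate also offer a handle on face selectivity. AcOH/THF/H2O removes the silyl group and returns 26.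

2. Step 16. What may go wrong: the ene oxidation loses site selectivity on the fully functionalised macrocycle (attack at the C4 methyl group or at C7–H) or over-oxidises. The fallback replaces the ene oxidation, sets out from 26 and comes back at 27. Hydroxyl-directed epoxidation of the isopropenyl group with VO(acac)2/t-BuOOH (the homoallylic C8 hydroxyl directs, the electron-poor dienone is inert) gives the 11,13-epoxide of 26 F4. Eliminative epoxide opening with Me3SiOTf/DBU, with proton loss from the methyl group, gives the 8,12-bis(trimethylsilyl) ether of 27 F5, and citric acid in MeOH releases 27.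

3. Step 14. What may go wrong: oxidative cleavage of the 1,2-diol, or oxidation of both carbinols instead of the propargylic one alone. The fallback avoids a free diol, sets out from 20 and commercial ethyl (S)-2-[(tert-butyldimethylsilyl)oxy]propanoate, and comes back at 24. i-Bu2AlH reduction of the ester at −78 °C gives (S)-2-[(tert-butyldimethylsilyl)oxy]propanal F6, and HC≡CMgBr adds to give (4S)-4-[(tert-butyldimethylsilyl)oxy]pent-1-yn-3-ol F7. Sonogashira coupling with 20 under the conditions of step 13 gives the mono-silylated enynol F8, and Dess–Martin periodinane oxidises its only free hydroxyl to the silyloxy ynone F9. n-Bu4NF buffered with AcOH removes the silyl group and returns 24 as a single C10 epimer, which is immaterial.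

**Further compounds**

F1 | step 15 | C9-iodo C8-hydroxy furanone (iodohydrin from 25) | IC[C@H](O)[C@@H](C(C)=C)[C@H](OC(=O)[C@@]1(C)O[C@@H]1C)/C=C(/C)C2=CC(=O)C(C)O2
F2 | step 15 | C8 triethylsilyl ether of F1 | IC[C@H](O[Si](CC)(CC)CC)[C@@H](C(C)=C)[C@H](OC(=O)[C@@]1(C)O[C@@H]1C)/C=C(/C)C2=CC(=O)C(C)O2
F3 | step 15 | C8-O-triethylsilyl ether of 26 | CC[Si](CC)(CC)O[C@H]1C[C@@]2(C)OC(=CC2=O)/C(C)=C\[C@@H](OC(=O)[C@@]3(C)O[C@@H]3C)[C@@H]1C(C)=C
F4 | step 16 | 11,13-epoxide of 26 (epimers at C11) | O[C@H]1C[C@@]2(C)OC(=CC2=O)/C(C)=C\[C@@H](OC(=O)[C@@]3(C)O[C@@H]3C)[C@@H]1C4(C)CO4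
F5 | step 16 | 8,12-bis(trimethylsilyl) ether of 27 | C[Si](C)(C)O[C@H]1C[C@@]2(C)OC(=CC2=O)/C(C)=C\[C@@H](OC(=O)[C@@]3(C)O[C@@H]3C)[C@@H]1C(CO[Si](C)(C)C)=C
F6 | step 14 | (S)-2-[(tert-butyldimethylsilyl)oxy]propanal | C[C@H](O[Si](C)(C)C(C)(C)C)C=O
F7 | step 14 | (4S)-4-[(tert-butyldimethylsilyl)oxy]pent-1-yn-3-ol (epimers at C3) | C[C@H](O[Si](C)(C)C(C)(C)C)C(O)C#C
F8 | step 14 | Sonogashira product of 20 and F7 (mono-silylated enynol) | C1O[C@@H]1[C@@H](C(C)=C)[C@H](OC(=O)[C@@]2(C)O[C@@H]2C)/C=C(/C)C#CC(O)[C@H](C)O[Si](C)(C)C(C)(C)C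
F9 | step 14 | silyloxy ynone (tert-butyldimethylsilyl ether of 24) | C1O[C@@H]1[C@@H](C(C)=C)[C@H](OC(=O)[C@@]2(C)O[C@@H]2C)/C=C(/C)C#CC(=O)[C@H](C)O[Si](C)(C)C(C)(C)C
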